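(The readings come from a simulation from invented constants, noise included.)

I began from a one-step world, in which each substrate takes one reagent, becomes target and stays target. The reagent waits in a second phase and reacts in the first, where everything else is.

- blue: substrate 0.65 M; reagent in the second phase 0.36 M; run made earlier
- flask: substrate 0.65 M; reagent in the second phase 0.715 M; time 10 min; volume of the second phase over the first 0.50

blue run (percent of the substrate charged)

| time / min | target / % |
|---|---|
| 0.167 | 5.0 |
| 0.500 | 7.9 |
| 0.833 | 7.2 |
| 1.33 | 5.2 |
| 2.00 | 1.5 |
| 2.50 | 0.9 |
| 3.00 | 1.2 |

(each reading ± 0.5 percentage points)

- in the second phase: reagent in the second phase; everything else is in the first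
- charges count per volume of the first phase; a concentration in a rate is the amount of a species over the volume of its own phase; every rate counts per litre of the first phase
- the earlier runs hold the two phases in the same ratio of volumes as the flask asked about
- a reading or a percentage of target counts all its forms, free or not

* time up to 10 min at which target stands highest
* the amount of target, in percent of the substrate charged, at that time
* earliest time at which at least nineteen twentieths of that best amount are there, in min
* latest time at which they still are, in min

In that world the number to watch was the reagent charged per substrate: 1.10 in the flask and 0.554 in the blue run. The target ceiling in the flask was 100%, and the substrate was the limiting reagent, since its charge was the smaller. The blue ceiling was 55.4%.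

The blue readings refused this. Target read 7.9% at 0.500 min and 1.2% at 3.00 min, so something was eating it, far below the ceiling. I supposed a second step in which target pairs with substrate into a side product. That route costs 0.5 reagent per substrate.

From this I took my own measure, the reserve: the reagent per substrate multiplied by 2, less one. Once the substrate is used, it is the largest share that can stand as target, and a negative reserve is the least share of substrate stranded. The blue run came to 10.8%, and the readings stayed under it. The flask came to 120%, so its ceiling stayed put, above the whole substrate.

The rest I could only place: spare reagent may attack target, so target should sink slowly after its peak. I committed to no peak height, only to substrate running out first.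

The forecast gave 14% (range 10% to 21%) at 0.42 min, held from 0.3 min to 0.56 min, on the ground that “target's loss seems to be tied less to reagent than its formation is”.

The flask gave 35.1% at 2.14 min, held from 1.11 min to 4.54 min: 21 percentage points above the forecast.

    reagent in the reaction phase ⇌ reagent in the second phase, rate k1*([reagent in the reaction phase] - [reagent in the second phase]/K1) per volume of the first phase (partition coefficient = 1.36, kL = 1.05 /s)
    reagent in the reaction phase → decomposition product (k = 5.32 × 10⁻⁵ /s)
    substrate + target → side product (k = 0.535 /M/s)
    crystals ⇌ target, rate k4*(cs4 - [target]) while solid is left; crystals form when [target] > cs4 (solubility = 13.0 mM, k = 4.66 /s)
    reagent in the reaction phase + target → over-reacted product (k = 0.0657 /M/s)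
    substrate + reagent in the reaction phase → target (k = 0.0655 /M/s)

At 2.14 min the flask's target of 35.1% counted 33.1% of crystals, beside 54.6% of side product. By 10.0 min the flask's substrate stood at 0.00519%, the first charge to run out, as its reserve of 120% said. The neighbour flask, charged with 1.6 M of substrate, has 0.447 reagent per substrate and a reserve of −10.6%, which strands at least 10.6% of its substrate. Its best target was 15.2%, and at 10.0 min the neighbour flask held 0% target and 13% substrate, more than that least share.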